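**Plan**
- Retrosynthetic cuts: (i) the aryl C5–propenyl bond (Suzuki, Br as placeholder); (ii) the C3 methyl is traced back to a C3–CO2Me group; (iii) the C3–C3a bond is opened by re-inserting that ester carbon between C3 and the arene, which gives a (2R)-flavanone; (iv) the flavanone C2–aryl bond (conjugate addition to a chromone); (v) the chromone back to a 2-hydroxyacetophenone.
- Enabling feature: in the dihydrofuran ring O1–C2–C3–C3a–C7a, the one-carbon substituent sits on C3, which is bonded directly to arene carbon C3a and flanked by the aryl-bearing C2. That array is exactly what results when the aryl carbon of a flavanone pyranone ring (O1–C2–C3–C4(=O)–C4a–C8a) shifts from the carbonyl carbon C4 to C3 and C4 is expelled from the ring.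
- Ring order forward: both benzene rings are bought; the pyranone ring is closed (chromone), arylated, then contracted six-to-five by an oxidative 1,2-aryl shift; the expelled ester carbon is reduced to CH3; the propenyl group is coupled last because an alkene would not survive the iodine(III) oxidant.
- Stereochemistry: C2 by catalyst control in the conjugate addition; C3 relayed from C2 in the stereospecific shift (trans); the E-alkene comes from the boronate.

Key step: step 4

Remark: the SMILES is read as the (2R,3R)-trans isomer. The sense of induction of the ligand in step 3 is assigned by analogy with β-substituted cyclic enones; should it prove opposite, the antipodal ligand would be used.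

**Route**

Step 1
Reactants: 1 1-(2-hydroxy-3-methoxyphenyl)ethanone; 2 N-bromosuccinimide
Product: 3 1-(5-bromo-2-hydroxy-3-methoxyphenyl)ethanone
Conditions: NBS (1.05 equiv), MeCN, 0 °C to rt
Reagents that add atoms: N-bromosuccinimide, O=C1CCC(=O)N1Br
Why: Electrophilic aromatic bromination, directed by the free phenol to its para position (C5), the only strongly activated open site, should give the bromide that later carries the propenyl group.

Step 2
Reactants: 3 1-(5-bromo-2-hydroxy-3-methoxyphenyl)ethanone; 4 N,N-dimethylformamide dimethyl acetal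
Product: 6 6-bromo-8-methoxy-4H-chromen-4-one, via enaminone 5 (not isolated)
Conditions: DMF-DMA (1.5 equiv), toluene, 100 °C; evaporate; conc. HCl, CH2Cl2, 40 °C
Reagents that add atoms: N,N-dimethylformamide dimethyl acetal, COC(OC)N(C)C
Why: Enaminone condensation of the methyl ketone, followed by acid-promoted addition–elimination of the phenol with loss of dimethylamine, is the standard chromone synthesis from 2-hydroxyacetophenones and closes the pyranone ring.

Step 3
Reactants: 6 6-bromo-8-methoxy-4H-chromen-4-one; 7 (3,4,5-trimethoxyphenyl)boronic acid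
Product: 8 (2R)-6-bromo-8-methoxy-2-(3,4,5-trimethoxyphenyl)-2,3-dihydro-4H-chromen-4-one
Conditions: Pd(OCOCF3)2 (5 mol%), (S)-t-BuPyOx (6 mol%), NH4PF6 (30 mol%), H2O (5 equiv), boronic acid (2 equiv), ClCH2CH2Cl, 60 °C
Reagents that add atoms: (3,4,5-trimethoxyphenyl)boronic acid, COc1cc(B(O)O)cc(OC)c1OC
Why: Pd(II)-catalysed asymmetric conjugate addition of an arylboronic acid to a chromone (Hayashi–Miyaura-type 1,4-addition with a pyridine–oxazoline ligand): aryl transfer from boron to cationic Pd(II), enantioface-selective insertion of the C2=C3 bond (the tert-butyl group of the ligand blocks one face, which sets C2 as R) and protonolysis of the Pd enolate by water, a cycle that stays at Pd(II) so that the C–Br bond should remain intact.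

Step 4
Reactants: 8 (2R)-6-bromo-8-methoxy-2-(3,4,5-trimethoxyphenyl)-2,3-dihydro-4H-chromen-4-one; 9 trimethyl orthoformate
Product: 12 methyl (2R,3R)-5-bromo-7-methoxy-2-(3,4,5-trimethoxyphenyl)-2,3-dihydro-1-benzofuran-3-carboxylate, via methyl enol ether 10 (not isolated), via trans-3-iodanyl ketal 11 (not isolated)
Conditions: PhI(OAc)2 (1.1 equiv), conc. H2SO4, HC(OMe)3 (solvent), 0 °C to rt; aq NaHCO3 work-up
Reagents that add atoms: trimethyl orthoformate, COC(OC)OC
Why: Acid and orthoformate convert the ketone into enol ether 10, which attacks the activated λ3-iodane through C3 on the face opposite the C2 aryl group and is capped by methanol at C4 to give the trans ketal 11; there the equatorial C3–I bond is antiperiplanar to the C4–C4a bond, so aryl carbon C4a shifts from C4 to C3 as iodobenzene leaves, and the expelled C4 becomes a dimethoxycarbenium centre that ends as the methyl ester. The closest known reaction type is the oxidative ring contraction of flavanones to methyl 2-aryl-2,3-dihydrobenzofuran-3-carboxylates with PhI(OAc)2/H2SO4 or thallium(III) nitrate in trimethyl orthoformate, a 1,2-aryl shift of the semipinacol kind. The five-membered ring is not closed end to end: it arises from the six-membered pyranone by a suprafacial 1,2-migration of C4a through a bridged phenonium (spiro three-membered) transition state, making C3–C4a and breaking C4–C4a. C2 is untouched, and C3 is set by the stereospecific shift with inversion at C3 (the aryl carbon enters anti to iodine), which from the trans iodane places the ester carbon trans to the C2 aryl group, giving (2R,3R), also the thermodynamically preferred epimer. The step needs migration of the fused aryl carbon instead of migration of the C2 aryl group (isoflavone) or loss of H-2 (flavone); this is secured by the C4 ketal (only this shift leaves an oxygen-stabilised cation), by the ring oxygen O1 ortho to C4a, by the diequatorial conformation of 11 and by the modest migratory aptitude of the 3,4,5-trimethoxyphenyl group (two meta methoxy groups), while the aryl bromide is inert and no alkene is yet present.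

Step 5
Reactants: 12 methyl (2R,3R)-5-bromo-7-methoxy-2-(3,4,5-trimethoxyphenyl)-2,3-dihydro-1-benzofuran-3-carboxylate
Product: 13 [(2R,3S)-5-bromo-7-methoxy-2-(3,4,5-trimethoxyphenyl)-2,3-dihydro-1-benzofuran-3-yl]methanol
Conditions: DIBAL-H (2.5 equiv), CH2Cl2, −78 to 0 °C; aq Rochelle salt
Reagents that add atoms: none
Why: Hydride reduction of the ester to the primary alcohol with a non-basic aluminium hydride at low temperature should leave the aryl bromide alone and avoid enolisation at C3 (epimerisation or E1cB opening of the β-aryloxy ester); the descriptor at C3 changes only through the priority rules.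

Step 6
Reactants: 13 [(2R,3S)-5-bromo-7-methoxy-2-(3,4,5-trimethoxyphenyl)-2,3-dihydro-1-benzofuran-3-yl]methanol; 14 4-methylbenzenesulfonyl chloride
Product: 15 [(2R,3S)-5-bromo-7-methoxy-2-(3,4,5-trimethoxyphenyl)-2,3-dihydro-1-benzofuran-3-yl]methyl 4-methylbenzenesulfonate
Conditions: TsCl (1.3 equiv), Et3N, DMAP (cat.), CH2Cl2, 0 °C to rt
Reagents that add atoms: 4-methylbenzenesulfonyl chloride, Cc1ccc(cc1)S(=O)(=O)Cl
Why: Sulfonylation (tosylation) of the unhindered primary alcohol under mild amine base activates the exocyclic carbon for hydride displacement without touching either stereocentre.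

Step 7
Reactants: 15 [(2R,3S)-5-bromo-7-methoxy-2-(3,4,5-trimethoxyphenyl)-2,3-dihydro-1-benzofuran-3-yl]methyl 4-methylbenzenesulfonate
Product: 16 (2R,3R)-5-bromo-7-methoxy-3-methyl-2-(3,4,5-trimethoxyphenyl)-2,3-dihydro-1-benzofuran
Conditions: LiEt3BH (2.5 equiv), THF, 0 °C to rt; aqueous quench
Reagents that add atoms: none
Why: SN2 displacement of a primary tosylate by lithium triethylborohydride (Super-Hydride reduction) should turn the expelled ring carbon into the C3 methyl group at a temperature at which the aryl bromide and the benzylic ether are inert, the reacting carbon not being a stereocentre.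

Step 8
Reactants: 16 (2R,3R)-5-bromo-7-methoxy-3-methyl-2-(3,4,5-trimethoxyphenyl)-2,3-dihydro-1-benzofuran; 17 4,4,5,5-tetramethyl-2-[(E)-prop-1-en-1-yl]-1,3,2-dioxaborolane
Product: 18 (2R,3R)-7-methoxy-3-methyl-5-[(E)-prop-1-en-1-yl]-2-(3,4,5-trimethoxyphenyl)-2,3-dihydro-1-benzofuran
Conditions: Pd(dppf)Cl2 (5 mol%), K2CO3 (3 equiv), 1,4-dioxane/H2O (4:1), 85 °C
Reagents that add atoms: 4,4,5,5-tetramethyl-2-[(E)-prop-1-en-1-yl]-1,3,2-dioxaborolane, C/C=C/B1OC(C)(C)C(C)(C)O1
Why: Suzuki–Miyaura cross-coupling of the aryl bromide with an (E)-alkenylboronate proceeds with retention of alkene geometry and, with no acidic C–H left next to a carbonyl group, should deliver the target without touching C2 or C3.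

**Compound list**

1 | 1-(2-hydroxy-3-methoxyphenyl)ethanone | CC(=O)c1cccc(OC)c1O | starting material
2 | N-bromosuccinimide | O=C1CCC(=O)N1Br | starting material
3 | 1-(5-bromo-2-hydroxy-3-methoxyphenyl)ethanone | CC(=O)c1cc(Br)cc(OC)c1O | intermediate
4 | N,N-dimethylformamide dimethyl acetal | COC(OC)N(C)C | starting material
5 | (E)-1-(5-bromo-2-hydroxy-3-methoxyphenyl)-3-(dimethylamino)prop-2-en-1-one (enaminone, not isolated) | CN(C)/C=C/C(=O)c1cc(Br)cc(OC)c1O | intermediate
6 | 6-bromo-8-methoxy-4H-chromen-4-one | O=c1ccoc2c(OC)cc(Br)cc12 | intermediate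
7 | (3,4,5-trimethoxyphenyl)boronic acid | COc1cc(B(O)O)cc(OC)c1OC | starting material
8 | (2R)-6-bromo-8-methoxy-2-(3,4,5-trimethoxyphenyl)-2,3-dihydro-4H-chromen-4-one | Brc1cc(OC)c2c(c1)C(=O)C[C@H](c1cc(OC)c(OC)c(OC)c1)O2 | intermediate
9 | trimethyl orthoformate | COC(OC)OC | starting material
10 | (2R)-6-bromo-4,8-dimethoxy-2-(3,4,5-trimethoxyphenyl)-2H-chromene (methyl enol ether, not isolated) | Brc1cc(OC)c2c(c1)C(OC)=C[C@H](c1cc(OC)c(OC)c(OC)c1)O2 | intermediate
11 | 2,3-trans-3-[acetoxy(phenyl)-λ3-iodanyl]-6-bromo-4,4,8-trimethoxy-2-(3,4,5-trimethoxyphenyl)chromane (not isolated) | Brc1cc(OC)c2c(c1)C(OC)(OC)[C@@H](I(OC(C)=O)c1ccccc1)[C@H](c1cc(OC)c(OC)c(OC)c1)O2 | intermediate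
12 | methyl (2R,3R)-5-bromo-7-methoxy-2-(3,4,5-trimethoxyphenyl)-2,3-dihydro-1-benzofuran-3-carboxylate | Brc1cc(OC)c2c(c1)[C@@H](C(=O)OC)[C@H](c1cc(OC)c(OC)c(OC)c1)O2 | intermediate
13 | [(2R,3S)-5-bromo-7-methoxy-2-(3,4,5-trimethoxyphenyl)-2,3-dihydro-1-benzofuran-3-yl]methanol | Brc1cc(OC)c2c(c1)[C@@H](CO)[C@H](c1cc(OC)c(OC)c(OC)c1)O2 | intermediate
14 | 4-methylbenzenesulfonyl chloride | Cc1ccc(cc1)S(=O)(=O)Cl | starting material
15 | [(2R,3S)-5-bromo-7-methoxy-2-(3,4,5-trimethoxyphenyl)-2,3-dihydro-1-benzofuran-3-yl]methyl 4-methylbenzenesulfonate | Brc1cc(OC)c2c(c1)[C@@H](COS(=O)(=O)c1ccc(C)cc1)[C@H](c1cc(OC)c(OC)c(OC)c1)O2 | intermediate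
16 | (2R,3R)-5-bromo-7-methoxy-3-methyl-2-(3,4,5-trimethoxyphenyl)-2,3-dihydro-1-benzofuran | Brc1cc(OC)c2c(c1)[C@@H](C)[C@H](c1cc(OC)c(OC)c(OC)c1)O2 | intermediate
17 | 4,4,5,5-tetramethyl-2-[(E)-prop-1-en-1-yl]-1,3,2-dioxaborolane | C/C=C/B1OC(C)(C)C(C)(C)O1 | starting material
18 | (2R,3R)-7-methoxy-3-methyl-5-[(E)-prop-1-en-1-yl]-2-(3,4,5-trimethoxyphenyl)-2,3-dihydro-1-benzofuran | C/C=C/c1cc(OC)c2c(c1)[C@@H](C)[C@H](c1cc(OC)c(OC)c(OC)c1)O2 | target

**Step count and risks**

Total step count: 8. Longest linear sequence: 8 steps (1 to 18).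

Steps most likely to fail:

Step 4. What may go wrong: migration of the C2 aryl group or loss of H-2 may compete with the wanted shift; the iodane may attack the electron-rich trimethoxyphenyl ring; acid-induced ionisation of the benzylic C2–O bond may erode the enantiomeric purity. Fallback (Wolff ring contraction under neutral, non-oxidising conditions), setting out from 8: kinetic enolisation (LiHMDS, THF, −78 °C) and acylation with 2,2,2-trifluoroethyl trifluoroacetate would give the 3-trifluoroacetyl ketone F1. Detrifluoroacetylative diazo transfer (MsN3, Et3N, H2O, MeCN) would give the 3-diazo ketone F2. Irradiation of F2 in methanol (about 350 nm) should trigger the Wolff rearrangement, in which the same aryl carbon moves from C4 to the carbene carbon C3, and methanol traps the ketene as the ester. A mixture of 12 and the cis ester F3 is expected; F3 would be equilibrated with catalytic NaOMe in MeOH at 0 °C, so that the sequence comes back to the route at 12.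

Step 3. What may go wrong: protodeboronation of the electron-rich boronic acid may outrun transmetalation; enantioface discrimination may be insufficient; the Pd enolate may open to the chalcone and so racemise the product. Fallback (resolution instead of asymmetric C–C bond formation), setting out from 3: Claisen–Schmidt condensation with 3,4,5-trimethoxybenzaldehyde (KOH, EtOH) would give the 2'-hydroxychalcone F4. Oxa-Michael cyclisation (NaOAc, EtOH, reflux) would give the racemic flavanone F5. Kinetic resolution by asymmetric transfer hydrogenation (Ru–TsDPEN, HCO2H/Et3N, to about half conversion, with the catalyst enantiomer that reduces the (2S)-ketone faster) should turn the unwanted enantiomer into the cis-flavan-4-ol F6 and leave the (2R)-ketone, which is separated by chromatography and rejoins the route at 8.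

Step 7. What may go wrong: the hindered hydride may act as a base (elimination to the exocyclic alkene and aromatisation to the benzofuran, destroying both stereocentres), or it may attack at sulfur and return the alcohol. Fallback (radical instead of ionic deoxygenation), setting out from 13: Appel iodination (I2, PPh3, imidazole, CH2Cl2) would give the primary iodide F7. Reduction with Bu3SnH (1.1 equiv) and AIBN in benzene at 80 °C, at high stannane concentration so that hydrogen transfer outruns a neophyl-type aryl shift, should cleave the alkyl C–I bond much faster than the aryl C–Br bond and come back to the route at 16.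

Further compounds
F1 | step 4 | (2R)-6-bromo-8-methoxy-3-(trifluoroacetyl)-2-(3,4,5-trimethoxyphenyl)-2,3-dihydro-4H-chromen-4-one | Brc1cc(OC)c2c(c1)C(=O)C(C(=O)C(F)(F)F)[C@H](c1cc(OC)c(OC)c(OC)c1)O2
F2 | step 4 | (2S)-6-bromo-3-diazo-8-methoxy-2-(3,4,5-trimethoxyphenyl)-2,3-dihydro-4H-chromen-4-one | Brc1cc(OC)c2c(c1)C(=O)C(=[N+]=[N-])[C@H](c1cc(OC)c(OC)c(OC)c1)O2
F3 | step 4 | methyl (2R,3S)-5-bromo-7-methoxy-2-(3,4,5-trimethoxyphenyl)-2,3-dihydro-1-benzofuran-3-carboxylate (cis epimer) | Brc1cc(OC)c2c(c1)[C@H](C(=O)OC)[C@H](c1cc(OC)c(OC)c(OC)c1)O2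
F4 | step 3 | (E)-1-(5-bromo-2-hydroxy-3-methoxyphenyl)-3-(3,4,5-trimethoxyphenyl)prop-2-en-1-one | COc1cc(/C=C/C(=O)c2cc(Br)cc(OC)c2O)cc(OC)c1OC
F5 | step 3 | rac-6-bromo-8-methoxy-2-(3,4,5-trimethoxyphenyl)-2,3-dihydro-4H-chromen-4-one | Brc1cc(OC)c2c(c1)C(=O)CC(c1cc(OC)c(OC)c(OC)c1)O2
F6 | step 3 | (2S,4S)-6-bromo-8-methoxy-2-(3,4,5-trimethoxyphenyl)chroman-4-ol (cis) | Brc1cc(OC)c2c(c1)[C@@H](O)C[C@@H](c1cc(OC)c(OC)c(OC)c1)O2
F7 | step 7 | (2R,3R)-5-bromo-3-(iodomethyl)-7-methoxy-2-(3,4,5-trimethoxyphenyl)-2,3-dihydro-1-benzofuran | Brc1cc(OC)c2c(c1)[C@@H](CI)[C@H](c1cc(OC)c(OC)c(OC)c1)O2
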